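## Retrosynthetic overview

1. Target 26 ⇐ phenol 25 by para-selective singlet-oxygen dearomatisation; the C–OOH stereocentre is set last.
2. 25 ⇐ aryl triflate 23 (Stille vinylation, desilylation); the isopropenyl and methyl propanoate arms ⇐ ring-A cleavage of trans-fused gem-dimethyl ketone 20 (Baeyer–Villiger, methanolysis, dehydration).
3. Ketone 17 ⇐ enone 15 by reductive methylation, which sets the ring-fusion CH trans to the angular methyl.
4. Key C–C bond: intermolecular asymmetric Michael addition of the (S)-1-phenylethylamine imine of 1-methyl-2-tetralone 9 to ethyl vinyl ketone (quaternary carbon), then aldol closure of ring A.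
5. Ring order: aromatic ring C (from 2,6-dimethoxytoluene) → ring B (Friedel–Crafts tetralone) → ring A (Robinson annulation), which is later cleaved.

Assumption: the facial sense of step 6 is taken from the established (S)-amine → (R)-adduct outcome with 2-methylcyclohexanone; the same topicity is named S here because the aryl carbon outranks the side chain. Tricyclic compounds use phenanthrene numbering, seco compounds naphthalene numbering.

## Route

Step 1
Reactants: 1 2,6-dimethoxytoluene; 2 succinic anhydride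
Product: 3 4-(2,4-dimethoxy-3-methylphenyl)-4-oxobutanoic acid
Conditions: AlCl3 (2.5 equiv), CH2Cl2/PhNO2, 0 °C
Reagents that add atoms: none
Why: Friedel–Crafts acylation occurs at C3 of 1, the only position activated ortho/para by both methoxy groups, and the deactivated keto acid does not react twice.

Step 2
Reactants: 3 4-(2,4-dimethoxy-3-methylphenyl)-4-oxobutanoic acid
Product: 4 4-(2,4-dimethoxy-3-methylphenyl)butanoic acid
Conditions: H2 (4 atm), 10% Pd/C, AcOH, cat. HClO4, 50 °C
Reagents that add atoms: none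
Why: Catalytic hydrogenolysis of the electron-rich benzylic ketone under acid gives the methylene while the carboxylic acid and aryl ethers are inert.

Step 3
Reactants: 4 4-(2,4-dimethoxy-3-methylphenyl)butanoic acid
Product: 5 5,7-dimethoxy-6-methyl-3,4-dihydronaphthalen-1(2H)-one
Conditions: polyphosphoric acid, 80 °C
Reagents that add atoms: none
Why: Intramolecular Friedel–Crafts acylation can only close onto the single free ortho position (para to the ring methyl), forming ring B.

Step 4
Reactants: 5 5,7-dimethoxy-6-methyl-3,4-dihydronaphthalen-1(2H)-one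
Product: 7 6,8-dimethoxy-4,7-dimethyl-1,2-dihydronaphthalene, via tertiary alcohol 6 (not isolated)
Conditions: MeMgBr, THF, 0 °C to rt; NH4Cl quench; then TsOH (cat.), PhMe, 80 °C
Reagents that add atoms: methylmagnesium bromide, C[Mg]Br
Why: Grignard 1,2-addition followed by acid-catalysed E1 dehydration gives the conjugated endocyclic styrene as the thermodynamic alkene.

Step 5
Reactants: 7 6,8-dimethoxy-4,7-dimethyl-1,2-dihydronaphthalene
Product: 9 5,7-dimethoxy-1,6-dimethyl-3,4-dihydronaphthalen-2(1H)-one (racemic), via epoxide 8 (not isolated)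
Conditions: mCPBA, NaHCO3, CH2Cl2, 0 °C; then TsOH (cat.), PhH, 60 °C
Reagents that add atoms: mCPBA (3-chloroperoxybenzoic acid), O=C(OO)c1cccc(Cl)c1
Why: Prilezhaev epoxidation of the electron-rich styrene and acid-induced Meinwald rearrangement (opening to the tertiary benzylic cation, 1,2-hydride shift) move the oxygen to C2 and give the 1-methyl-2-tetralone.

Step 6
Reactants: 9 5,7-dimethoxy-1,6-dimethyl-3,4-dihydronaphthalen-2(1H)-one; 10 (S)-1-phenylethylamine; 11 pent-1-en-3-one (ethyl vinyl ketone)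
Product: 14 (S)-5,7-dimethoxy-1,6-dimethyl-1-(3-oxopentyl)-3,4-dihydronaphthalen-2(1H)-one, via imine 12 (not isolated), via adduct imine 13 (not isolated)
Conditions: 10, TsOH (cat.), PhMe, reflux (Dean–Stark); then 11, THF, rt to 40 °C, 3 d; then 20% aq. AcOH, rt
Reagents that add atoms: water, O
Why: In this d'Angelo-type asymmetric Michael addition the conjugated secondary-enamine tautomer of the chiral imine adds through its benzylic carbon to the enone in an aza-ene-like transition state on the face anti to the auxiliary phenyl group, which sets the quaternary carbon as S, and mild acid hydrolysis releases the 1,5-diketone.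

Step 7
Reactants: 14 (S)-5,7-dimethoxy-1,6-dimethyl-1-(3-oxopentyl)-3,4-dihydronaphthalen-2(1H)-one
Product: 15 (R)-6,8-dimethoxy-1,4a,7-trimethyl-4,4a,9,10-tetrahydrophenanthren-2(3H)-one
Conditions: NaOMe (0.5 equiv), MeOH, 60 °C; recrystallise to raise ee
Reagents that add atoms: none
Why: Intramolecular aldol condensation (second stage of the Robinson annulation) of the ethyl-ketone α-CH2 onto the tetralone carbonyl and dehydration closes ring A as the conjugated enone, and the quaternary centre cannot epimerise.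

Step 8
Reactants: 15 (R)-6,8-dimethoxy-1,4a,7-trimethyl-4,4a,9,10-tetrahydrophenanthren-2(3H)-one
Product: 17 (4aR,10aS)-6,8-dimethoxy-1,1,4a,7-tetramethyl-3,4,4a,9,10,10a-hexahydrophenanthren-2(1H)-one (trans-fused), via lithium enolate 16 (not isolated)
Conditions: Li (2.5 equiv), NH3(l)/THF, t-BuOH (1.0 equiv), −78 °C; then MeI (excess), −78 to −33 °C
Reagents that add atoms: iodomethane, CI
Why: In this Stork reductive alkylation the dissolving-metal reduction protonates the enone β-carbon axially to give the trans ring fusion (new CH anti to the angular methyl), and the regiospecific lithium enolate is C-methylated to install the gem-dimethyl group.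

Step 9
Reactants: 17 (4aR,10aS)-6,8-dimethoxy-1,1,4a,7-tetramethyl-3,4,4a,9,10,10a-hexahydrophenanthren-2(1H)-one
Product: 18 (4aR,10aS)-6,8-dihydroxy-1,1,4a,7-tetramethyl-3,4,4a,9,10,10a-hexahydrophenanthren-2(1H)-one
Conditions: BBr3 (4 equiv), CH2Cl2, −78 to 0 °C; aq. work-up under Ar
Reagents that add atoms: none
Why: Lewis-acid ether cleavage (SN2 at methyl) removes both aryl methyl ethers while the hindered ketone is untouched.

Step 10
Reactants: 18 (4aR,10aS)-6,8-dihydroxy-1,1,4a,7-tetramethyl-3,4,4a,9,10,10a-hexahydrophenanthren-2(1H)-one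
Product: 19 (4aR,10aS)-8-hydroxy-1,1,4a,7-tetramethyl-6-(triisopropylsilyloxy)-3,4,4a,9,10,10a-hexahydrophenanthren-2(1H)-one
Conditions: TIPSCl (1.05 equiv), imidazole, DMF, 0 °C
Reagents that add atoms: chlorotriisopropylsilane, CC(C)[Si](Cl)(C(C)C)C(C)C
Why: The bulky silyl chloride silylates the phenol with an ortho hydrogen (C6–OH) much faster than the 2,6-disubstituted C8–OH, giving site-selective monoprotection.

Step 11
Reactants: 19 (4aR,10aS)-8-hydroxy-1,1,4a,7-tetramethyl-6-(triisopropylsilyloxy)-3,4,4a,9,10,10a-hexahydrophenanthren-2(1H)-one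
Product: 20 8-O-triflate of 19 (4aR,10aS)
Conditions: Tf2O, pyridine, CH2Cl2, −20 to 0 °C
Reagents that add atoms: trifluoromethanesulfonic anhydride, FC(F)(F)S(=O)(=O)OS(=O)(=O)C(F)(F)F
Why: O-Sulfonylation of the remaining hindered phenol with the small, highly reactive anhydride proceeds at low temperature without enol triflate formation at the ketone.

Step 12
Reactants: 20 8-O-triflate of 19
Product: 21 trans-fused ε-lactone (oxygen inserted between the carbonyl carbon and the gem-dimethyl carbon of 20; ring-fusion CH is S and the quaternary carbon R)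
Conditions: mCPBA, NaHCO3, CH2Cl2, rt, 48 h
Reagents that add atoms: mCPBA (3-chloroperoxybenzoic acid), O=C(OO)c1cccc(Cl)c1
Why: Baeyer–Villiger oxidation proceeds with migration of the tertiary carbon with retention, and the triflate- and silyloxy-substituted arene is too electron-poor to be oxidised.

Step 13
Reactants: 21 trans-fused ε-lactone
Product: 22 methyl 3-[(1R,2S)-2-(2-hydroxypropan-2-yl)-1,6-dimethyl-5-(trifluoromethylsulfonyloxy)-7-(triisopropylsilyloxy)-1,2,3,4-tetrahydronaphthalen-1-yl]propanoate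
Conditions: TsOH·H2O (cat.), MeOH, rt to 40 °C
Reagents that add atoms: methanol, CO
Why: Acid-catalysed transesterification (acyl–oxygen cleavage) of the seven-membered lactone in excess methanol gives the methyl ester and the tertiary carbinol and leaves the aryl triflate and aryl silyl ether intact.

Step 14
Reactants: 22 methyl 3-[(1R,2S)-2-(2-hydroxypropan-2-yl)-1,6-dimethyl-5-(trifluoromethylsulfonyloxy)-7-(triisopropylsilyloxy)-1,2,3,4-tetrahydronaphthalen-1-yl]propanoate
Product: 23 methyl 3-[(1R,2R)-1,6-dimethyl-2-(prop-1-en-2-yl)-5-(trifluoromethylsulfonyloxy)-7-(triisopropylsilyloxy)-1,2,3,4-tetrahydronaphthalen-1-yl]propanoate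
Conditions: SOCl2, pyridine, CH2Cl2, −20 to 0 °C
Reagents that add atoms: none
Why: E2-type dehydration through the chlorosulfite removes a proton from the unhindered methyl groups instead of the shielded ring CH next to the quaternary carbon, giving the isopropenyl group without touching the stereocentres.

Step 15
Reactants: 23 methyl 3-[(1R,2R)-1,6-dimethyl-2-(prop-1-en-2-yl)-5-(trifluoromethylsulfonyloxy)-7-(triisopropylsilyloxy)-1,2,3,4-tetrahydronaphthalen-1-yl]propanoate
Product: 24 methyl 3-[(1R,2R)-5-ethenyl-1,6-dimethyl-2-(prop-1-en-2-yl)-7-(triisopropylsilyloxy)-1,2,3,4-tetrahydronaphthalen-1-yl]propanoate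
Conditions: Bu3SnCH=CH2, Pd(PPh3)4 (10 mol%), LiCl, 1,4-dioxane, 100 °C
Reagents that add atoms: tributyl(vinyl)stannane, C=C[Sn](CCCC)(CCCC)CCCC
Why: Stille cross-coupling of the aryl triflate installs the vinyl group under neutral conditions tolerated by the ester, silyl ether and isopropenyl group.

Step 16
Reactants: 24 methyl 3-[(1R,2R)-5-ethenyl-1,6-dimethyl-2-(prop-1-en-2-yl)-7-(triisopropylsilyloxy)-1,2,3,4-tetrahydronaphthalen-1-yl]propanoate
Product: 25 methyl 3-[(1R,2R)-5-ethenyl-7-hydroxy-1,6-dimethyl-2-(prop-1-en-2-yl)-1,2,3,4-tetrahydronaphthalen-1-yl]propanoate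
Conditions: TBAF, AcOH (1:1), THF, 0 °C
Reagents that add atoms: none
Why: Fluoride-mediated desilylation cleaves the aryl Si–O bond rapidly, and the acetic acid buffer keeps the phenoxide from attacking the ester.

Step 17
Reactants: 25 methyl 3-[(1R,2R)-5-ethenyl-7-hydroxy-1,6-dimethyl-2-(prop-1-en-2-yl)-1,2,3,4-tetrahydronaphthalen-1-yl]propanoate
Product: 26 trigonochinene C, methyl 3-[(1R,2R,4aR)-5-ethenyl-4a-hydroperoxy-1,6-dimethyl-7-oxo-2-(prop-1-en-2-yl)-1,2,3,4,4a,7-hexahydronaphthalen-1-yl]propanoate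
Conditions: O2, rose bengal (2 mol%), hν (visible), MeOH/CH2Cl2, −20 °C, stop at full conversion; separate the minor C4a epimer by chromatography
Reagents that add atoms: dioxygen (as singlet oxygen), O=O
Why: Singlet-oxygen dearomatisation of the para-alkylphenol ([4+2] addition across the ipso/para carbons, then opening to the para-hydroperoxy dienone) is much faster than ene reaction at the 1,1-disubstituted alkenes, and axial attack on the half-chair with equatorial isopropenyl and pseudoaxial C1-methyl places OOH syn to that methyl (4aR), as in 6β-attack on steroidal 3,5-dienols.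

## Compound list

1 | 2,6-dimethoxytoluene | COc1cccc(OC)c1C | starting material
2 | succinic anhydride | O=C1CCC(=O)O1 | starting material
3 | 4-(2,4-dimethoxy-3-methylphenyl)-4-oxobutanoic acid | COc1ccc(C(=O)CCC(=O)O)c(OC)c1C | intermediate
4 | 4-(2,4-dimethoxy-3-methylphenyl)butanoic acid | COc1ccc(CCCC(=O)O)c(OC)c1C | intermediate
5 | 5,7-dimethoxy-6-methyl-3,4-dihydronaphthalen-1(2H)-one | COc1c(C)c(OC)cc2c1CCCC2=O | intermediate
6 | 5,7-dimethoxy-1,6-dimethyl-1,2,3,4-tetrahydronaphthalen-1-ol (racemic, not isolated) | COc1c(C)c(OC)cc2c1CCCC2(C)O | intermediate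
7 | 6,8-dimethoxy-4,7-dimethyl-1,2-dihydronaphthalene | COc1c(C)c(OC)cc2c1CCC=C2C | intermediate
8 | 4,6-dimethoxy-5,7b-dimethyl-1a,2,3,7b-tetrahydronaphtho[1,2-b]oxirene (racemic, not isolated) | COc1c(C)c(OC)cc2c1CCC3OC23C | intermediate
9 | 5,7-dimethoxy-1,6-dimethyl-3,4-dihydronaphthalen-2(1H)-one (racemic) | COc1c(C)c(OC)cc2c1CCC(=O)C2C | intermediate
10 | (S)-1-phenylethylamine | C[C@H](N)c1ccccc1 | starting material
11 | pent-1-en-3-one (ethyl vinyl ketone) | C=CC(=O)CC | starting material
12 | N-[(S)-1-phenylethyl]imine of 9 (in equilibrium with its conjugated enamine, not isolated) | COc1c(C)c(OC)cc2c1CCC(=N[C@@H](C)c3ccccc3)C2C | intermediate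
13 | N-[(S)-1-phenylethyl]imine of 14, (S) at the quaternary carbon (not isolated) | COc1c(C)c(OC)cc2c1CCC(=N[C@@H](C)c3ccccc3)[C@@]2(C)CCC(=O)CC | intermediate
14 | (S)-5,7-dimethoxy-1,6-dimethyl-1-(3-oxopentyl)-3,4-dihydronaphthalen-2(1H)-one | COc1c(C)c(OC)cc2c1CCC(=O)[C@@]2(C)CCC(=O)CC | intermediate
15 | (R)-6,8-dimethoxy-1,4a,7-trimethyl-4,4a,9,10-tetrahydrophenanthren-2(3H)-one | COc1c(C)c(OC)cc2c1CCC3=C(C)C(=O)CC[C@@]23C | intermediate
16 | lithium enolate of the trans-fused 1-methyl ketone (not isolated) | COc1c(C)c(OC)cc2c1CC[C@H]3[C@@]2(C)CCC([O-])=C3C.[Li+] | intermediate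
17 | (4aR,10aS)-6,8-dimethoxy-1,1,4a,7-tetramethyl-3,4,4a,9,10,10a-hexahydrophenanthren-2(1H)-one | COc1c(C)c(OC)cc2c1CC[C@H]3[C@@]2(C)CCC(=O)C3(C)C | intermediate
18 | (4aR,10aS)-6,8-dihydroxy-1,1,4a,7-tetramethyl-3,4,4a,9,10,10a-hexahydrophenanthren-2(1H)-one | Oc1c(C)c(O)cc2c1CC[C@H]3[C@@]2(C)CCC(=O)C3(C)C | intermediate
19 | (4aR,10aS)-8-hydroxy-1,1,4a,7-tetramethyl-6-(triisopropylsilyloxy)-3,4,4a,9,10,10a-hexahydrophenanthren-2(1H)-one | Oc1c(C)c(O[Si](C(C)C)(C(C)C)C(C)C)cc2c1CC[C@H]3[C@@]2(C)CCC(=O)C3(C)C | intermediate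
20 | 8-O-triflate of 19 (4aR,10aS) | FC(F)(F)S(=O)(=O)Oc1c(C)c(O[Si](C(C)C)(C(C)C)C(C)C)cc2c1CC[C@H]3[C@@]2(C)CCC(=O)C3(C)C | intermediate
21 | trans-fused ε-lactone from Baeyer–Villiger oxidation of 20 (ring-fusion CH S, quaternary carbon R) | FC(F)(F)S(=O)(=O)Oc1c(C)c(O[Si](C(C)C)(C(C)C)C(C)C)cc2c1CC[C@H]3[C@@]2(C)CCC(=O)OC3(C)C | intermediate
22 | methyl 3-[(1R,2S)-2-(2-hydroxypropan-2-yl)-1,6-dimethyl-5-(trifluoromethylsulfonyloxy)-7-(triisopropylsilyloxy)-1,2,3,4-tetrahydronaphthalen-1-yl]propanoate | FC(F)(F)S(=O)(=O)Oc1c(C)c(O[Si](C(C)C)(C(C)C)C(C)C)cc2c1CC[C@H](C(C)(C)O)[C@@]2(C)CCC(=O)OC | intermediate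
23 | methyl 3-[(1R,2R)-1,6-dimethyl-2-(prop-1-en-2-yl)-5-(trifluoromethylsulfonyloxy)-7-(triisopropylsilyloxy)-1,2,3,4-tetrahydronaphthalen-1-yl]propanoate | FC(F)(F)S(=O)(=O)Oc1c(C)c(O[Si](C(C)C)(C(C)C)C(C)C)cc2c1CC[C@H](C(=C)C)[C@@]2(C)CCC(=O)OC | intermediate
24 | methyl 3-[(1R,2R)-5-ethenyl-1,6-dimethyl-2-(prop-1-en-2-yl)-7-(triisopropylsilyloxy)-1,2,3,4-tetrahydronaphthalen-1-yl]propanoate | C=Cc1c(C)c(O[Si](C(C)C)(C(C)C)C(C)C)cc2c1CC[C@H](C(=C)C)[C@@]2(C)CCC(=O)OC | intermediate
25 | methyl 3-[(1R,2R)-5-ethenyl-7-hydroxy-1,6-dimethyl-2-(prop-1-en-2-yl)-1,2,3,4-tetrahydronaphthalen-1-yl]propanoate | C=Cc1c(C)c(O)cc2c1CC[C@H](C(=C)C)[C@@]2(C)CCC(=O)OC | intermediate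
26 | trigonochinene C, methyl 3-[(1R,2R,4aR)-5-ethenyl-4a-hydroperoxy-1,6-dimethyl-7-oxo-2-(prop-1-en-2-yl)-1,2,3,4,4a,7-hexahydronaphthalen-1-yl]propanoate | C=CC1=C(C)C(=O)C=C2[C@]1(OO)CC[C@H](C(=C)C)[C@@]2(C)CCC(=O)OC | target

## Step count and risks

Total steps: 17. Longest linear sequence: 17 steps (1 → 26).

**Step 17 (photooxygenation).** This is the most likely to fail: the facial selectivity at the new C–OOH centre rests on a conformational argument and may be modest, and singlet oxygen could also attack the isopropenyl group. The fallback changes the order of the last events; it sets out from carbinol 22 and comes back at target 26. Stille vinylation of 22 (conditions of step 15) gives the vinyl carbinol silyl ether F1, and TBAF/AcOH gives the phenol carbinol F2. Photooxygenation (O2, rose bengal, hν) then gives the hydroperoxy dienone carbinol F3. No isopropenyl group is exposed to singlet oxygen at this stage, and the bulkier tertiary carbinol should hold the half-chair with the C1 methyl pseudoaxial more firmly, so axial attack syn to the methyl is favoured. The hydroperoxide is masked as the triethylsilyl peroxide carbinol F4 (TESCl, imidazole, 0 °C; the tertiary alcohol does not silylate). Burgess reagent (PhH, 50 °C) dehydrates it to the isopropenyl triethylsilyl peroxide F5, and HF·pyridine in THF releases 26.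

**Step 14 (dehydration).** The tertiary carbinol may give some tetrasubstituted alkene or tertiary chloride. The fallback avoids the carbinol altogether; it sets out from ketone 20 and comes back at ester 23. NH2OH·HCl/NaOAc in EtOH gives the ketoxime F6. Beckmann fragmentation (TsCl, pyridine, 70 °C) cleaves the bond to the gem-dimethyl carbon and forms the isopropenyl group directly, giving the seco nitrile F7. DIBAL-H at −78 °C gives the seco aldehyde F8, Pinnick oxidation (NaClO2, NaH2PO4, 2-methylbut-2-ene) gives the seco acid F9, and TMSCHN2 in MeOH/PhMe gives 23.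

**Step 8 (reductive methylation).** Over-reduction of the electron-rich arene, O-methylation or proton-transfer polyalkylation can erode the yield. The fallback replaces the dissolving metal by alkylation then hydrogenation; it sets out from enone 15 and comes back at ketone 17. KOtBu/MeI in t-BuOH methylates the extended enolate at the α-carbon with deconjugation to give the β,γ-unsaturated gem-dimethyl ketone F10. H2 over Pd/C in EtOAc then adds from the face opposite the angular methyl to give trans-fused 17.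

## Further compounds

F1 | step 17 | methyl 3-[(1R,2S)-5-ethenyl-2-(2-hydroxypropan-2-yl)-1,6-dimethyl-7-(triisopropylsilyloxy)-1,2,3,4-tetrahydronaphthalen-1-yl]propanoate | C=Cc1c(C)c(O[Si](C(C)C)(C(C)C)C(C)C)cc2c1CC[C@H](C(C)(C)O)[C@@]2(C)CCC(=O)OC
F2 | step 17 | methyl 3-[(1R,2S)-5-ethenyl-7-hydroxy-2-(2-hydroxypropan-2-yl)-1,6-dimethyl-1,2,3,4-tetrahydronaphthalen-1-yl]propanoate | C=Cc1c(C)c(O)cc2c1CC[C@H](C(C)(C)O)[C@@]2(C)CCC(=O)OC
F3 | step 17 | methyl 3-[(1R,2S,4aR)-5-ethenyl-4a-hydroperoxy-2-(2-hydroxypropan-2-yl)-1,6-dimethyl-7-oxo-1,2,3,4,4a,7-hexahydronaphthalen-1-yl]propanoate | C=CC1=C(C)C(=O)C=C2[C@]1(OO)CC[C@H](C(C)(C)O)[C@@]2(C)CCC(=O)OC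
F4 | step 17 | triethylsilyl peroxide of F3 | C=CC1=C(C)C(=O)C=C2[C@]1(OO[Si](CC)(CC)CC)CC[C@H](C(C)(C)O)[C@@]2(C)CCC(=O)OC
F5 | step 17 | triethylsilyl peroxide of 26 | C=CC1=C(C)C(=O)C=C2[C@]1(OO[Si](CC)(CC)CC)CC[C@H](C(=C)C)[C@@]2(C)CCC(=O)OC
F6 | step 14 | oxime of ketone 20 (4aR,10aS) | FC(F)(F)S(=O)(=O)Oc1c(C)c(O[Si](C(C)C)(C(C)C)C(C)C)cc2c1CC[C@H]3[C@@]2(C)CCC(=NO)C3(C)C
F7 | step 14 | 3-[(1R,2R)-1,6-dimethyl-2-(prop-1-en-2-yl)-5-(trifluoromethylsulfonyloxy)-7-(triisopropylsilyloxy)-1,2,3,4-tetrahydronaphthalen-1-yl]propanenitrile | FC(F)(F)S(=O)(=O)Oc1c(C)c(O[Si](C(C)C)(C(C)C)C(C)C)cc2c1CC[C@H](C(=C)C)[C@@]2(C)CCC#N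
F8 | step 14 | 3-[(1R,2R)-1,6-dimethyl-2-(prop-1-en-2-yl)-5-(trifluoromethylsulfonyloxy)-7-(triisopropylsilyloxy)-1,2,3,4-tetrahydronaphthalen-1-yl]propanal | FC(F)(F)S(=O)(=O)Oc1c(C)c(O[Si](C(C)C)(C(C)C)C(C)C)cc2c1CC[C@H](C(=C)C)[C@@]2(C)CCC=O
F9 | step 14 | 3-[(1R,2R)-1,6-dimethyl-2-(prop-1-en-2-yl)-5-(trifluoromethylsulfonyloxy)-7-(triisopropylsilyloxy)-1,2,3,4-tetrahydronaphthalen-1-yl]propanoic acid | FC(F)(F)S(=O)(=O)Oc1c(C)c(O[Si](C(C)C)(C(C)C)C(C)C)cc2c1CC[C@H](C(=C)C)[C@@]2(C)CCC(=O)O
F10 | step 8 | (S)-6,8-dimethoxy-1,1,4a,7-tetramethyl-3,4,4a,9-tetrahydrophenanthren-2(1H)-one | COc1c(C)c(OC)cc2c1CC=C3[C@@]2(C)CCC(=O)C3(C)C
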